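| flask | solid substrate | partner | remark | time |
|---|---|---|---|---|
| north | 0.34 M | 2 equiv | run made earlier |  |
| south | 0.77 M | 2 equiv | run made earlier |  |
| north-east | 0.51 M | 3 equiv | run made earlier |  |
| flask | 0.51 M | 2.00 equiv |  | 15 h |

| run | time / h | mono adduct / % | starting material / % | solid substrate / % |
|---|---|---|---|---|
| north | 1.00 | 0.9 | 21.7 | 79.1 |
| north | 1.50 | 1.2 | 27.2 | 72.9 |
| north | 2.50 | 0.4 | 36.9 | 62.3 |
| north | 4.00 | 1.5 | 42.7 | 53.7 |
| north | 8.00 | 5.6 | 50.2 | 44.8 |
| north | 12.0 | 7.3 | 51.2 | 40.8 |
| south | 1.00 | 0 | 8.8 | 91.0 |
| south | 1.50 | 0.6 | 11.5 | 88.0 |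
| south | 2.50 | 0.5 | 15.9 | 83.1 |
| south | 4.00 | 2.2 | 18.5 | 78.7 |
| south | 8.00 | 3.9 | 21.7 | 73.4 |
| south | 12.0 | 5.1 | 21.1 | 70.6 |
| north-east | 2.50 | 1.2 | 24.4 | 75.0 |
| north-east | 5.00 | 3.8 | 30.4 | 64.5 |
| north-east | 8.00 | 6.2 | 32.4 | 59.9 |
| north-east | 10.0 | 8.1 | 32.1 | 58.3 |
| north-east | 12.0 | 8.0 | 32.0 | 53.3 |

(scatter of a reading: 0.5 percentage points)

- solid, in amounts per volume of the solution: solid substrate
- at the start none of the solid substrate is in solution
- starting material means what is dissolved; the solid is not counted in it
- starting material is what solid substrate becomes in solution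

1. how much mono adduct there is at 15 h, in percent of the solid substrate charged
2. concentration of starting material in solution at 15 h, in percent of saturation

At early times the solid fed the solution with a lag: in the north run, starting material stood at 21.7% after 1.00 h against 51.2% after 12.0 h, which I read as a first-order approach with a time of 1.81 h.

I then took the part of the charge that is neither solid nor dissolved. With the dissolved level on its plateau and partner near its charge, the loss is pseudo-first-order in partner, so this share should follow equivalents times time after the lag, with the loading cancelled.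

| run | partner | time | share |
|---|---|---|---|
| north | 2 equiv | 12.0 h | 8.00% |
| south | 2 equiv | 12.0 h | 8.30% |
| north-east | 3 equiv | 10.0 h | 9.60% |
| north-east | 3 equiv | 12.0 h | 14.7% |

North and south agree despite their loadings; the later north-east reading lies high.

For the flask, I scaled north and south to a turnover share of 10.6% at 15 h. One number was not enough: mono adduct made up 76.1% of the share in those runs, giving 8.03%. The hourly loss times the lag, set against the plateau, gave 95.7% of saturation.

The forecast gave 8% and 95%, holding that “this is saturation, with solid still present”.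

The flask gave 7.54% and 95.3%, and its three adducts summed to 10.9%.

    partner + mono adduct → double product (k = 0.00100 L mol⁻¹ min⁻¹)
    partner + double product → tris adduct (k = 3.00 × 10⁻⁴ L mol⁻¹ min⁻¹)
    solid substrate ⇌ starting material, rate k3*(cs3 - [starting material]) while solid is left; crystals form when [starting material] > cs3 (solubility = 0.180 M, k = 0.00820 min⁻¹)
    partner + tris adduct → tetra adduct (k = 9.20 × 10⁻⁶ L mol⁻¹ min⁻¹)
    starting material + partner → mono adduct (k = 4.20 × 10⁻⁴ L mol⁻¹ min⁻¹)

At 15.0 h, the flask made starting material 1.02 times as fast as it used it, and mono adduct 1.87 times as fast. Dissolved material was thus nearly steady while mono adduct still rose.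

For the same charges read at 40 h, the neighbour flask, the share scaled to 30.7%. That neighbour flask held 29.1% of the solid substrate charged as mono adduct, double product and tris adduct together; mono adduct alone stood at 12.4% of that charge, and 75% of the charged partner was left.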